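The route rests on cutting the O1–C2 bond of the dihydrofuran ring. Because C2 carries the para-oxygenated guaiacyl ring, its benzylic alcohol ionises under mild acid to an O-silylated para-quinone methide cation, which the phenol oxygen on C7a of ring B captures in a 5-exo closure. In that one operation the furan ring, the O1–C2 bond and the C2 stereocentre (trans to C3) are formed from either carbinol epimer. The precursor is therefore an acyclic 1-aryl-2-(2-hydroxyaryl)propane-1,3-diol in which only C3 is set, by an auxiliary-controlled aldol reaction; C9 stays a free alcohol, ready for late esterification with protected p-coumaric acid.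

Key step: step 12

Remarks and assumptions:
- Positions follow the dihydrobenzofuran core of the target (O1, C2, C3, C3a to C7a; C9 is the CH2O carbon on C3).
- TBDPS = tert-butyldiphenylsilyl, TIPS = tri(propan-2-yl)silyl, TBS = tert-butyldimethylsilyl; "TBDPSO" etc. denote the silyloxy groups.
- The C9 hydroxyl is carried unprotected through the ring closure, since it could only close an oxetane; this removes a protection and a deprotection.
- The guaiacyl oxygen carries the bulky TIPS group so that the silyl group stays on the oxocarbenium ion and survives hydride and hydrogenolysis.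
- The (R)-auxiliary is required: it gives the (2R) acyl centre, which becomes C3 with the S descriptor once the acyl carbon is reduced to C9.
- The auxiliary, allyl bromide, benzyl bromide and the silyl chlorides are taken as commercial.

Step 1
Reactants: 1 dihydroconiferyl alcohol
Product: 2 3-[3-methoxy-4-(prop-2-en-1-yloxy)phenyl]propan-1-ol
Conditions: allyl bromide, K2CO3, acetone, reflux
Reagents that add atoms: allyl bromide, C=CCBr
Why: Williamson ether synthesis; K2CO3 deprotonates only the phenol, so the primary alcohol should stay untouched.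

Step 2
Reactants: 2 3-[3-methoxy-4-(prop-2-en-1-yloxy)phenyl]propan-1-ol
Product: 3 tert-butyl{3-[3-methoxy-4-(prop-2-en-1-yloxy)phenyl]propoxy}diphenylsilane
Conditions: TBDPSCl, imidazole, DMF, 0 °C → rt
Reagents that add atoms: tert-butyl(chloro)diphenylsilane, CC(C)(C)[Si](Cl)(c1ccccc1)c1ccccc1
Why: Imidazole-promoted silylation of the only hydroxyl group; the TBDPS ether should survive the later heat, acid, hydride and hydrogenolysis.

Step 3
Reactants: 3 tert-butyl{3-[3-methoxy-4-(prop-2-en-1-yloxy)phenyl]propoxy}diphenylsilane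
Product: 4 2-methoxy-6-(prop-2-en-1-yl)-4-[3-(TBDPSO)propyl]phenol
Conditions: N,N-diethylaniline, 200 °C, degassed
Reagents that add atoms: none
Why: Aromatic Claisen rearrangement; one ortho position carries OMe and the para position the side chain, so the allyl group should migrate only to the free ortho carbon, the future C3a.

Step 4
Reactants: 4 2-methoxy-6-(prop-2-en-1-yl)-4-[3-(TBDPSO)propyl]phenol
Product: 5 2-(benzyloxy)-1-methoxy-3-(prop-2-en-1-yl)-5-[3-(TBDPSO)propyl]benzene
Conditions: BnBr, K2CO3, DMF, 60 °C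
Reagents that add atoms: benzyl bromide, BrCc1ccccc1
Why: Williamson benzylation of the hindered phenol; the benzyl ether is orthogonal to every silyl ether in the route and is removed later by hydrogenolysis.

Step 5
Reactants: 5 2-(benzyloxy)-1-methoxy-3-(prop-2-en-1-yl)-5-[3-(TBDPSO)propyl]benzene
Product: 6 2-{2-(benzyloxy)-3-methoxy-5-[3-(TBDPSO)propyl]phenyl}acetaldehyde
Conditions: OsO4 (2 mol%), NaIO4, 2,6-lutidine, dioxane/H2O, rt
Reagents that add atoms: sodium periodate, [Na+].[O-]I(=O)(=O)=O (terminal oxygen source, relayed through catalytic osmium tetroxide, O=[Os](=O)(=O)=O)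
Why: Lemieux–Johnson oxidative cleavage of the terminal alkene (dihydroxylation, then glycol cleavage); the lutidine buffer should suppress over-oxidation, and the crude aldehyde is used at once.

Step 6
Reactants: 6 2-{2-(benzyloxy)-3-methoxy-5-[3-(TBDPSO)propyl]phenyl}acetaldehyde
Product: 7 2-{2-(benzyloxy)-3-methoxy-5-[3-(TBDPSO)propyl]phenyl}acetic acid
Conditions: NaClO2, NaH2PO4, 2-methyl-2-butene, t-BuOH/H2O, 0 °C → rt
Reagents that add atoms: sodium chlorite, [Na+].[O-]Cl=O
Why: Pinnick oxidation; the alkene scavenger removes hypochlorous acid, so the electron-rich ring should not be chlorinated.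

Step 7
Reactants: 7 2-{2-(benzyloxy)-3-methoxy-5-[3-(TBDPSO)propyl]phenyl}acetic acid; 8 (4R)-4-benzyl-1,3-oxazolidin-2-one
Product: 10 (4R)-4-benzyl-3-(2-{2-(benzyloxy)-3-methoxy-5-[3-(TBDPSO)propyl]phenyl}acetyl)-1,3-oxazolidin-2-one, via mixed pivalic anhydride 9 (not isolated)
Conditions: PivCl, Et3N, THF, −20 °C; then 8, LiCl, −20 °C → rt
Reagents that add atoms: pivaloyl chloride, CC(C)(C)C(Cl)=O (its acyl group is carried only in intermediate 9)
Why: N-acylation of the oxazolidinone through a mixed anhydride, which is attacked at its less hindered arylacetyl carbonyl; this avoids the ketene formation typical of arylacetyl chlorides.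

Step 8
Reactants: 11 vanillin
Product: 12 3-methoxy-4-(TIPSO)benzaldehyde
Conditions: TIPSCl, imidazole, DMF, rt
Reagents that add atoms: chlorotri(propan-2-yl)silane, CC(C)[Si](Cl)(C(C)C)C(C)C
Why: Phenol silylation; the TIPS ether masks the acidic phenol for the aldol step and is bulky enough to stay in place in steps 10 to 12.

Step 9
Reactants: 10 (4R)-4-benzyl-3-(2-{2-(benzyloxy)-3-methoxy-5-[3-(TBDPSO)propyl]phenyl}acetyl)-1,3-oxazolidin-2-one; 12 3-methoxy-4-(TIPSO)benzaldehyde
Product: 14 (4R)-4-benzyl-3-[(2R,3R)-2-{2-(benzyloxy)-3-methoxy-5-[3-(TBDPSO)propyl]phenyl}-3-hydroxy-3-[3-methoxy-4-(TIPSO)phenyl]propanoyl]-1,3-oxazolidin-2-one, via dibutylboron Z-enolate 13 (not isolated)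
Conditions: Bu2BOTf, iPr2NEt, CH2Cl2, −78 → 0 °C; 12, −78 → 0 °C; then pH 7 buffer, MeOH, H2O2, 0 °C
Reagents that add atoms: dibutylboron triflate, CCCCB(CCCC)OS(=O)(=O)C(F)(F)F (its Bu2B group is carried only in intermediate 13)
Why: Evans syn aldol reaction; the Z-boron enolate should react through a chair transition state with the auxiliary carbonyl turned away from the enolate oxygen, so the aldehyde reaches the face remote from the C4 benzyl group, which sets the acyl α-carbon (future C3) as R and the carbinol as R, the latter being erased in step 12.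

Step 10
Reactants: 14 the syn aldol adduct
Product: 15 (1R,2S)-2-{2-(benzyloxy)-3-methoxy-5-[3-(TBDPSO)propyl]phenyl}-1-[3-methoxy-4-(TIPSO)phenyl]propane-1,3-diol
Conditions: LiBH4, MeOH (1 equiv), THF, 0 °C
Reagents that add atoms: none
Why: Reductive cleavage of the N-acyl oxazolidinone; hydride should attack the exocyclic carbonyl and take it down to the C9 alcohol faster than enolisation or retro-aldol cleavage, so C3 keeps its geometry (the descriptor changes from R to S only because the acyl carbon loses priority).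

Step 11
Reactants: 15 the O-benzyl diol
Product: 16 (1R,2S)-2-{2-hydroxy-3-methoxy-5-[3-(TBDPSO)propyl]phenyl}-1-[3-methoxy-4-(TIPSO)phenyl]propane-1,3-diol
Conditions: H2 (1 atm), 10% Pd/C, EtOAc, rt
Reagents that add atoms: none
Why: Hydrogenolysis of the aryl benzyl ether; in neutral ethyl acetate the silyl ethers are inert and the secondary benzylic alcohol should be cleaved far more slowly than the O-benzyl group.

Step 12
Reactants: 16 the phenol triol (either carbinol epimer)
Product: 18 [(2R,3S)-7-methoxy-2-[3-methoxy-4-(TIPSO)phenyl]-5-[3-(TBDPSO)propyl]-2,3-dihydro-1-benzofuran-3-yl]methanol, via O-silyl para-quinone methide cation 17 (not isolated)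
Conditions: (+)-camphor-10-sulfonic acid (10 mol%), CH2Cl2, −20 → 0 °C; then Et3N
Reagents that add atoms: none
Why: Protonation of the C2 hydroxyl of either carbinol epimer and loss of water should give a benzylic cation that the para-silyloxy oxygen of the guaiacyl ring stabilises as the O-silyl para-quinone methide 17, and the ring-B phenol oxygen adds to its exocyclic carbon to form O1–C2. The closest known reaction type is the acid-promoted cyclisation of 1-(4-oxygenated aryl)-2-(2-hydroxyaryl)propane-1,3-diols to trans-2-aryl-2,3-dihydrobenzofurans, the laboratory counterpart of the last step of phenylcoumaran biosynthesis. The dihydrofuran ring closes in a 5-exo-trig mode, O1 attacking the methide carbon C2. The new C2 stereocentre is controlled by the existing C3 centre: the aryl group takes the face opposite the C3 hydroxymethyl group, and because ionisation and closure are reversible the trans (2R,3S) ring should also be the thermodynamic end point, which makes the carbinol configuration of 16 irrelevant. The step needs trans diastereoselectivity and capture by the phenol in preference to loss of a proton or of formaldehyde; the first is secured by the C3 substituent, the second by the C7a phenol sitting five atoms from C2 (the C9 hydroxyl could only close a four-membered ring), by the low temperature and by the bulky TIPS group, which resists transfer from the oxocarbenium oxygen. C3 bears no acidifying group and should keep its configuration.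

Step 13
Reactants: 19 p-coumaric acid
Product: 21 (E)-3-[4-(TBSO)phenyl]prop-2-enoic acid, via bis-silylated coumarate 20 (not isolated)
Conditions: TBSCl (2.2 equiv), imidazole, DMF, rt; then AcOH/THF/H2O, rt
Reagents that add atoms: tert-butyl(chloro)dimethylsilane, CC(C)(C)[Si](C)(C)Cl
Why: Exhaustive silylation followed by selective hydrolysis of the very labile silyl ester, which should leave the aryl silyl ether intact and the acid free for coupling.

Step 14
Reactants: 18 the dihydrobenzofuran C9 alcohol; 21 (E)-3-[4-(TBSO)phenyl]prop-2-enoic acid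
Product: 22 [(2R,3S)-7-methoxy-2-[3-methoxy-4-(TIPSO)phenyl]-5-[3-(TBDPSO)propyl]-2,3-dihydro-1-benzofuran-3-yl]methyl (E)-3-[4-(TBSO)phenyl]prop-2-enoate
Conditions: EDC·HCl, DMAP, CH2Cl2, 0 °C → rt
Reagents that add atoms: none
Why: Steglich esterification; the C9 alcohol is the only free hydroxyl in 18 and every phenol is silylated, so a single ester should form with the E alkene unchanged.

Step 15
Reactants: 22 the tris-silylated ester
Product: 23 [(2R,3S)-2-(4-hydroxy-3-methoxyphenyl)-5-(3-hydroxypropyl)-7-methoxy-2,3-dihydro-1-benzofuran-3-yl]methyl (E)-3-(4-hydroxyphenyl)prop-2-enoate (CNP0202924.1)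
Conditions: TBAF, AcOH, THF, 0 °C → rt
Reagents that add atoms: none
Why: Fluoride-mediated global desilylation of the two aryl silyl ethers and the primary TBDPS ether; the acetic acid buffer should protect the cinnamate ester and prevent phenoxide-driven reopening of the O1–C2 bond.

Compound list
1 | dihydroconiferyl alcohol, 4-(3-hydroxypropyl)-2-methoxyphenol | COc1cc(CCCO)ccc1O | starting material
2 | 3-[3-methoxy-4-(prop-2-en-1-yloxy)phenyl]propan-1-ol | COc1cc(CCCO)ccc1OCC=C | intermediate
3 | tert-butyl{3-[3-methoxy-4-(prop-2-en-1-yloxy)phenyl]propoxy}diphenylsilane | COc1cc(CCCO[Si](c2ccccc2)(c2ccccc2)C(C)(C)C)ccc1OCC=C | intermediate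
4 | 2-methoxy-6-(prop-2-en-1-yl)-4-[3-(tert-butyldiphenylsilyloxy)propyl]phenol | COc1cc(CCCO[Si](c2ccccc2)(c2ccccc2)C(C)(C)C)cc(CC=C)c1O | intermediate
5 | 2-(benzyloxy)-1-methoxy-3-(prop-2-en-1-yl)-5-[3-(tert-butyldiphenylsilyloxy)propyl]benzene | COc1cc(CCCO[Si](c2ccccc2)(c2ccccc2)C(C)(C)C)cc(CC=C)c1OCc1ccccc1 | intermediate
6 | 2-{2-(benzyloxy)-3-methoxy-5-[3-(tert-butyldiphenylsilyloxy)propyl]phenyl}acetaldehyde | COc1cc(CCCO[Si](c2ccccc2)(c2ccccc2)C(C)(C)C)cc(CC=O)c1OCc1ccccc1 | intermediate
7 | 2-{2-(benzyloxy)-3-methoxy-5-[3-(tert-butyldiphenylsilyloxy)propyl]phenyl}acetic acid | COc1cc(CCCO[Si](c2ccccc2)(c2ccccc2)C(C)(C)C)cc(CC(=O)O)c1OCc1ccccc1 | intermediate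
8 | (4R)-4-benzyl-1,3-oxazolidin-2-one | O=C1OC[C@@H](Cc2ccccc2)N1 | starting material
9 | mixed anhydride of acid 7 and 2,2-dimethylpropanoic acid | COc1cc(CCCO[Si](c2ccccc2)(c2ccccc2)C(C)(C)C)cc(CC(=O)OC(=O)C(C)(C)C)c1OCc1ccccc1 | intermediate (not isolated)
10 | (4R)-4-benzyl-3-(2-{2-(benzyloxy)-3-methoxy-5-[3-(tert-butyldiphenylsilyloxy)propyl]phenyl}acetyl)-1,3-oxazolidin-2-one | COc1cc(CCCO[Si](c2ccccc2)(c2ccccc2)C(C)(C)C)cc(CC(=O)N2C(=O)OC[C@H]2Cc2ccccc2)c1OCc1ccccc1 | intermediate
11 | vanillin, 4-hydroxy-3-methoxybenzaldehyde | COc1cc(C=O)ccc1O | starting material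
12 | 3-methoxy-4-[tri(propan-2-yl)silyloxy]benzaldehyde | COc1cc(C=O)ccc1O[Si](C(C)C)(C(C)C)C(C)C | intermediate
13 | dibutylboron Z-enolate of imide 10 | CCCCB(CCCC)O/C(=C\c1cc(CCCO[Si](c2ccccc2)(c2ccccc2)C(C)(C)C)cc(OC)c1OCc1ccccc1)N1C(=O)OC[C@H]1Cc1ccccc1 | intermediate (not isolated)
14 | (4R)-4-benzyl-3-[(2R,3R)-2-{2-(benzyloxy)-3-methoxy-5-[3-(tert-butyldiphenylsilyloxy)propyl]phenyl}-3-hydroxy-3-{3-methoxy-4-[tri(propan-2-yl)silyloxy]phenyl}propanoyl]-1,3-oxazolidin-2-one | COc1cc([C@H](O)[C@H](C(=O)N2C(=O)OC[C@H]2Cc2ccccc2)c2cc(CCCO[Si](c3ccccc3)(c3ccccc3)C(C)(C)C)cc(OC)c2OCc2ccccc2)ccc1O[Si](C(C)C)(C(C)C)C(C)C | intermediate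
15 | (1R,2S)-2-{2-(benzyloxy)-3-methoxy-5-[3-(tert-butyldiphenylsilyloxy)propyl]phenyl}-1-{3-methoxy-4-[tri(propan-2-yl)silyloxy]phenyl}propane-1,3-diol | COc1cc([C@H](O)[C@H](CO)c2cc(CCCO[Si](c3ccccc3)(c3ccccc3)C(C)(C)C)cc(OC)c2OCc2ccccc2)ccc1O[Si](C(C)C)(C(C)C)C(C)C | intermediate
16 | (1R,2S)-2-{2-hydroxy-3-methoxy-5-[3-(tert-butyldiphenylsilyloxy)propyl]phenyl}-1-{3-methoxy-4-[tri(propan-2-yl)silyloxy]phenyl}propane-1,3-diol (key-step precursor; the 1S epimer, if present, is carried along) | COc1cc([C@H](O)[C@H](CO)c2cc(CCCO[Si](c3ccccc3)(c3ccccc3)C(C)(C)C)cc(OC)c2O)ccc1O[Si](C(C)C)(C(C)C)C(C)C | intermediate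
17 | O-TIPS para-quinone methide cation, the C2 benzylic cation of 16 in its quinoid oxocarbenium form | COC1=CC(=C[C@H](CO)c2cc(CCCO[Si](c3ccccc3)(c3ccccc3)C(C)(C)C)cc(OC)c2O)C=CC1=[O+][Si](C(C)C)(C(C)C)C(C)C | intermediate (not isolated)
18 | [(2R,3S)-7-methoxy-2-{3-methoxy-4-[tri(propan-2-yl)silyloxy]phenyl}-5-[3-(tert-butyldiphenylsilyloxy)propyl]-2,3-dihydro-1-benzofuran-3-yl]methanol (key-step product) | COc1cc([C@@H]2Oc3c(OC)cc(CCCO[Si](c4ccccc4)(c4ccccc4)C(C)(C)C)cc3[C@H]2CO)ccc1O[Si](C(C)C)(C(C)C)C(C)C | intermediate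
19 | p-coumaric acid, (E)-3-(4-hydroxyphenyl)prop-2-enoic acid | O=C(O)/C=C/c1ccc(O)cc1 | starting material
20 | tert-butyldimethylsilyl (E)-3-[4-(tert-butyldimethylsilyloxy)phenyl]prop-2-enoate | CC(C)(C)[Si](C)(C)OC(=O)/C=C/c1ccc(O[Si](C)(C)C(C)(C)C)cc1 | intermediate (not isolated)
21 | (E)-3-[4-(tert-butyldimethylsilyloxy)phenyl]prop-2-enoic acid | O=C(O)/C=C/c1ccc(O[Si](C)(C)C(C)(C)C)cc1 | intermediate
22 | [(2R,3S)-7-methoxy-2-{3-methoxy-4-[tri(propan-2-yl)silyloxy]phenyl}-5-[3-(tert-butyldiphenylsilyloxy)propyl]-2,3-dihydro-1-benzofuran-3-yl]methyl (E)-3-[4-(tert-butyldimethylsilyloxy)phenyl]prop-2-enoate | COc1cc([C@@H]2Oc3c(OC)cc(CCCO[Si](c4ccccc4)(c4ccccc4)C(C)(C)C)cc3[C@H]2COC(=O)/C=C/c2ccc(O[Si](C)(C)C(C)(C)C)cc2)ccc1O[Si](C(C)C)(C(C)C)C(C)C | intermediate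
23 | [(2R,3S)-2-(4-hydroxy-3-methoxyphenyl)-5-(3-hydroxypropyl)-7-methoxy-2,3-dihydro-1-benzofuran-3-yl]methyl (E)-3-(4-hydroxyphenyl)prop-2-enoate | COc1cc([C@@H]2Oc3c(OC)cc(CCCO)cc3[C@H]2COC(=O)/C=C/c2ccc(O)cc2)ccc1O | target

Total step count: 15
Longest linear sequence: 13 steps (steps 1 to 7, 9 to 12, 14 and 15); steps 8 and 13 are side branches.

Steps most likely to fail

1. Step 12 (ring closure).
- What may go wrong: the cation may lose the C3 proton, or the C9 carbon as formaldehyde, faster than the phenol captures it, giving stilbene-type material. The silyl group may also be transferred from the oxocarbenium oxygen, leaving a free phenol that spoils the later esterification.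
- Fallback through the neutral quinone methide, setting out from 16: the aryl TIPS ether alone would be cleaved with TBAF (1 equiv, THF, −20 °C; aryl silyl ethers react far faster than the primary TBDPS ether) to give the bis-phenol triol F1.
- With pyridinium p-toluenesulfonate in CH2Cl2 at rt, the 4-hydroxybenzyl alcohol of F1 should lose water to the neutral para-quinone methide F2 (not isolated). F2 is a weaker electrophile than the cation and sheds a proton or formaldehyde less readily.
- Conjugate 1,6-addition of the ring-B phenol to F2 should give the trans-dihydrobenzofuran phenol F3.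
- Mitsunobu esterification of the C9 alcohol of F3 with unprotected p-coumaric acid 19 (PPh3, DIAD, THF, 0 °C) would give the coumarate F4; the carboxylic acid is far more acidic than either phenol and should be the pronucleophile engaged.
- TBAF/AcOH in THF would then remove the TBDPS group, and the fallback arrives at the target 23.

2. Step 9 (aldol reaction).
- What may go wrong: incomplete enolisation of the hindered, ortho-disubstituted arylacetyl imide, reversal of the addition to the electron-rich aldehyde during work-up, or erosion of facial control.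
- Fallback by alkylation and aryl addition, setting out from 10: C3 is set by auxiliary-controlled alkylation, and the C2 carbinol, whose configuration does not matter, is built afterwards.
- The titanium enolate of 10 (TiCl4, iPr2NEt, CH2Cl2, 0 °C) would be alkylated irreversibly with benzyl chloromethyl ether on the face remote from the auxiliary benzyl group, giving the (2S)-α-(benzyloxymethyl) imide F5. The new carbon is now C9 and the acyl carbon becomes C2, so the same (R)-auxiliary delivers the required C3 configuration.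
- LiBH4 (THF, MeOH, 0 °C) would give the primary alcohol F6.
- Dess–Martin oxidation (NaHCO3, CH2Cl2, 0 °C) would give the aldehyde F7, which is used cold and without chromatography because its α-centre is configurationally fragile.
- Separately, 4-bromo-2-methoxyphenol would be silylated (TIPSCl, imidazole, DMF) to the aryl bromide F8 and converted with magnesium turnings in THF into the Grignard reagent F9.
- Addition of F9 to F7 at −78 °C would give the secondary alcohol F10 as a mixture at the carbinol.
- Hydrogenolysis of both benzyl ethers (H2, Pd(OH)2/C, EtOAc) would bring the fallback back to the route at 16, as a carbinol mixture that step 12 accepts.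

3. Step 10 (reductive removal of the auxiliary).
- What may go wrong: base-induced retro-aldol cleavage or epimerisation at C3 under the hydride conditions, or hydride attack at the ring carbonyl of the hindered imide, which opens the oxazolidinone instead of releasing it.
- Fallback through the acid, setting out from 14: hydrolysis with LiOH/H2O2 (THF/H2O, 0 °C), in which the weakly basic hydroperoxide attacks the exocyclic carbonyl selectively, would give the β-hydroxy acid F11.
- Chemoselective reduction of the carboxylic acid with BH3·SMe2 (THF, 0 °C → rt) would bring the fallback back to the route at 15.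

Further compounds
F1 | step 12 | (1R,2S)-1-(4-hydroxy-3-methoxyphenyl)-2-{2-hydroxy-3-methoxy-5-[3-(tert-butyldiphenylsilyloxy)propyl]phenyl}propane-1,3-diol | COc1cc([C@H](O)[C@H](CO)c2cc(CCCO[Si](c3ccccc3)(c3ccccc3)C(C)(C)C)cc(OC)c2O)ccc1O
F2 | step 12 | neutral para-quinone methide, 4-[(2S)-3-hydroxy-2-{2-hydroxy-3-methoxy-5-[3-(tert-butyldiphenylsilyloxy)propyl]phenyl}propylidene]-2-methoxycyclohexa-2,5-dien-1-one | COC1=CC(=C[C@H](CO)c2cc(CCCO[Si](c3ccccc3)(c3ccccc3)C(C)(C)C)cc(OC)c2O)C=CC1=O
F3 | step 12 | 4-[(2R,3S)-3-(hydroxymethyl)-7-methoxy-5-[3-(tert-butyldiphenylsilyloxy)propyl]-2,3-dihydro-1-benzofuran-2-yl]-2-methoxyphenol | COc1cc([C@@H]2Oc3c(OC)cc(CCCO[Si](c4ccccc4)(c4ccccc4)C(C)(C)C)cc3[C@H]2CO)ccc1O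
F4 | step 12 | [(2R,3S)-2-(4-hydroxy-3-methoxyphenyl)-7-methoxy-5-[3-(tert-butyldiphenylsilyloxy)propyl]-2,3-dihydro-1-benzofuran-3-yl]methyl (E)-3-(4-hydroxyphenyl)prop-2-enoate | COc1cc([C@@H]2Oc3c(OC)cc(CCCO[Si](c4ccccc4)(c4ccccc4)C(C)(C)C)cc3[C@H]2COC(=O)/C=C/c2ccc(O)cc2)ccc1O
F5 | step 9 | (4R)-4-benzyl-3-[(2S)-3-(benzyloxy)-2-{2-(benzyloxy)-3-methoxy-5-[3-(tert-butyldiphenylsilyloxy)propyl]phenyl}propanoyl]-1,3-oxazolidin-2-one | COc1cc(CCCO[Si](c2ccccc2)(c2ccccc2)C(C)(C)C)cc([C@@H](COCc2ccccc2)C(=O)N2C(=O)OC[C@H]2Cc2ccccc2)c1OCc1ccccc1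
F6 | step 9 | (2R)-3-(benzyloxy)-2-{2-(benzyloxy)-3-methoxy-5-[3-(tert-butyldiphenylsilyloxy)propyl]phenyl}propan-1-ol | COc1cc(CCCO[Si](c2ccccc2)(c2ccccc2)C(C)(C)C)cc([C@@H](COCc2ccccc2)CO)c1OCc1ccccc1
F7 | step 9 | (2S)-3-(benzyloxy)-2-{2-(benzyloxy)-3-methoxy-5-[3-(tert-butyldiphenylsilyloxy)propyl]phenyl}propanal | COc1cc(CCCO[Si](c2ccccc2)(c2ccccc2)C(C)(C)C)cc([C@@H](COCc2ccccc2)C=O)c1OCc1ccccc1
F8 | step 9 | (4-bromo-2-methoxyphenoxy)tri(propan-2-yl)silane | COc1cc(Br)ccc1O[Si](C(C)C)(C(C)C)C(C)C
F9 | step 9 | bromo{3-methoxy-4-[tri(propan-2-yl)silyloxy]phenyl}magnesium | COc1cc([Mg]Br)ccc1O[Si](C(C)C)(C(C)C)C(C)C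
F10 | step 9 | (2S)-3-(benzyloxy)-2-{2-(benzyloxy)-3-methoxy-5-[3-(tert-butyldiphenylsilyloxy)propyl]phenyl}-1-{3-methoxy-4-[tri(propan-2-yl)silyloxy]phenyl}propan-1-ol, mixture at C1 | COc1cc(C(O)[C@H](COCc2ccccc2)c2cc(CCCO[Si](c3ccccc3)(c3ccccc3)C(C)(C)C)cc(OC)c2OCc2ccccc2)ccc1O[Si](C(C)C)(C(C)C)C(C)C
F11 | step 10 | (2R,3R)-2-{2-(benzyloxy)-3-methoxy-5-[3-(tert-butyldiphenylsilyloxy)propyl]phenyl}-3-hydroxy-3-{3-methoxy-4-[tri(propan-2-yl)silyloxy]phenyl}propanoic acid | COc1cc([C@H](O)[C@H](C(=O)O)c2cc(CCCO[Si](c3ccccc3)(c3ccccc3)C(C)(C)C)cc(OC)c2OCc2ccccc2)ccc1O[Si](C(C)C)(C(C)C)C(C)C
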